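**Retrosynthetic overview**
1. Target ⇐ global O‑debenzylation of its 4',6'‑di‑O‑benzyl ether (naphthalene A = the 4,5‑dimethoxy‑7‑methyl‑2‑naphthol half, unprimed locants; naphthalene B = the methyl‑bearing half, primed locants).
2. The biaryl C1–C1' bond, the 2‑OH and the 2'‑CH3 are traced back together to one ether C–O bond: a 2‑naphthylmethyl 2‑naphthyl ether that rearranges by a double‑dearomative [3,3] shift (O becomes OH, OCH2 becomes CH3).
3. That ether C–O bond is the only bond made between the halves: site‑selective Mitsunobu coupling of a naphthalene‑1,3‑diol (A) with a naphthalen‑2‑ylmethanol (B), then O‑methylation of the remaining peri‑OH.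
4. Second ring of A: lateral lithiation, acylation and Claisen cyclisation of methyl 2‑methoxy‑4,6‑dimethylbenzoate (from 3,5‑dimethylanisole). Second ring of B: Stobbe condensation and ring closure from 6‑bromovanillin (Br blocks the wrong ortho position, then is removed).
5. Ring order: second ring of A (step 2), second ring of B (step 4); no ring is formed after the union.

Assumption: the SMILES carries no stereodescriptor, so no stereocentre has to be set; the hindered 1,1'‑axis is taken as unspecified and the compound is made racemic about this axis.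

**Step 1**
Reactants: 1 3,5-dimethylanisole; 2 methyl chloroformate
Product: 3 methyl 2-methoxy-4,6-dimethylbenzoate
Conditions: n-BuLi (1.1 equiv), TMEDA (1.1 equiv), Et2O, 0 °C → rt, 4 h; then cannulated into 2 (2.5 equiv), THF, −78 °C
Reagents that add atoms: none
Why: Directed ortho-metalation: OMe directs lithiation to the ring position next to it (both ortho positions are equivalent), and inverse quench into excess chloroformate stops at the ester.

**Step 2**
Reactants: 3 methyl 2-methoxy-4,6-dimethylbenzoate; 4 N-methoxy-N-methylacetamide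
Product: 6 8-methoxy-6-methylnaphthalene-1,3-diol, via keto ester 5 (not isolated)
Conditions: LiN(i-Pr)2 (1.2 equiv), THF, −78 °C; 4 (1.3 equiv), −78 → 0 °C; AcOH (1.3 equiv); then KOt-Bu (3 equiv), THF, 0 °C → rt; aq. HCl, under N2
Reagents that add atoms: none
Why: Lateral lithiation of the ortho-methyl of the hindered benzoate, acylation by the Weinreb amide to aryl acetone 5, then intramolecular Claisen (Dieckmann-type) condensation onto the ester gives a 1,3-diketone that aromatises to the naphthalene-1,3-diol.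

**Step 3**
Reactants: 7 6-bromovanillin (2-bromo-4-hydroxy-5-methoxybenzaldehyde); 8 dimethyl succinate
Product: 9 (E)-4-(2-bromo-4-hydroxy-5-methoxyphenyl)-3-(methoxycarbonyl)but-3-enoic acid
Conditions: LiOMe (3.5 equiv), MeOH, reflux, 48 h; aq. HCl
Reagents that add atoms: none
Why: Stobbe condensation: the succinate enolate adds to the aldehyde and the lactone intermediate opens irreversibly to the (E)-half-ester with the aryl group cis to the CH2CO2H arm; the phenoxide only slows the addition.

**Step 4**
Reactants: 9 (E)-4-(2-bromo-4-hydroxy-5-methoxyphenyl)-3-(methoxycarbonyl)but-3-enoic acid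
Product: 10 methyl 4,6-diacetoxy-8-bromo-5-methoxy-2-naphthoate
Conditions: Ac2O, NaOAc, 140 °C, 3 h
Reagents that add atoms: acetic anhydride, CC(=O)OC(C)=O
Why: Stobbe ring closure (mixed anhydride/ketene, intramolecular acylation) can only occur at the position between the side chain and OMe because the other ortho position carries Br; the new naphthol and the phenol are acetylated in the same pot.

**Step 5**
Reactants: 10 methyl 4,6-diacetoxy-8-bromo-5-methoxy-2-naphthoate
Product: 11 methyl 4,6-diacetoxy-5-methoxy-2-naphthoate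
Conditions: H2 (1 atm), Pd/C (10 wt% Pd), NaOAc (1.5 equiv), EtOAc, rt
Reagents that add atoms: none
Why: Pd-catalysed hydrodehalogenation of the aryl C–Br bond, buffered with NaOAc so that the ester and the aryl acetates survive; this removes the peri substituent before the biaryl bond is made.

**Step 6**
Reactants: 11 methyl 4,6-diacetoxy-5-methoxy-2-naphthoate
Product: 13 methyl 4,6-bis(benzyloxy)-5-methoxy-2-naphthoate, via dihydroxy ester 12 (not isolated)
Conditions: K2CO3 (5 equiv), MeOH, rt, 1 h, N2; MeOH evaporated; then BnBr (3 equiv), DMF, 60 °C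
Reagents that add atoms: benzyl bromide, BrCc1ccccc1
Why: Methanolysis of the two aryl acetates followed by Williamson O-benzylation of both phenoxides in the same flask; the methyl ester is unaffected by K2CO3 in MeOH.

**Step 7**
Reactants: 13 methyl 4,6-bis(benzyloxy)-5-methoxy-2-naphthoate
Product: 14 [4,6-bis(benzyloxy)-5-methoxynaphthalen-2-yl]methanol
Conditions: LiAlH4 (1.5 equiv), THF, 0 °C; then H2O
Reagents that add atoms: none
Why: Hydride reduction of the methyl ester to the primary benzylic alcohol; benzyl and methyl aryl ethers are inert.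

**Step 8**
Reactants: 6 8-methoxy-6-methylnaphthalene-1,3-diol; 14 [4,6-bis(benzyloxy)-5-methoxynaphthalen-2-yl]methanol
Product: 15 3-{[4,6-bis(benzyloxy)-5-methoxynaphthalen-2-yl]methoxy}-8-methoxy-6-methylnaphthalen-1-ol
Conditions: PPh3 (1.3 equiv) and DIAD (1.3 equiv) premixed at 0 °C, then 14 and 6 (1.3 equiv), toluene–THF, 0 °C → rt
Reagents that add atoms: none
Why: Mitsunobu etherification: the 3-OH of 6 is free and the more acidic phenol, whereas the 1-OH is held in a peri hydrogen bond to 8-OMe and is more hindered, so the 3-oxygen displaces the alkoxyphosphonium of 14; this forms the fragment-linking C–O bond and differentiates the two oxygens of naphthalene A.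

**Step 9**
Reactants: 15 3-{[4,6-bis(benzyloxy)-5-methoxynaphthalen-2-yl]methoxy}-8-methoxy-6-methylnaphthalen-1-ol
Product: 16 3-{[4,6-bis(benzyloxy)-5-methoxynaphthalen-2-yl]methoxy}-1,8-dimethoxy-6-methylnaphthalene
Conditions: MeI (3 equiv), K2CO3 (3 equiv), DMF, 50 °C
Reagents that add atoms: iodomethane, CI
Why: Williamson O-methylation of the only remaining acidic site, the peri naphthol.

**Step 10**
Reactants: 16 3-{[4,6-bis(benzyloxy)-5-methoxynaphthalen-2-yl]methoxy}-1,8-dimethoxy-6-methylnaphthalene
Product: 18 1-[4,6-bis(benzyloxy)-5-methoxy-2-methylnaphthalen-1-yl]-4,5-dimethoxy-7-methylnaphthalen-2-ol, via keto-isotoluene 17 (not isolated)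
Conditions: degassed 1,2-dichlorobenzene (0.02 M), 2,6-lutidine (0.5 equiv), sealed tube, 180 °C, 4–8 h, Ar
Reagents that add atoms: none
Why: Proposed new method: a thermal double-dearomative benzyl-Claisen ([3,3]-sigmatropic) shift in which the O–CH2 bond and the two bond-fixed C1=C2 bonds of the naphthalenes act as the allyl vinyl ether unit, so that a chair transition state breaks O–CH2 and joins C1 of naphthalene A (ortho to the ether oxygen, para to 4-OMe, strongly nucleophilic) to C1' of naphthalene B (allylic terminus of the 2-naphthylmethyl unit, whose developing positive charge is stabilised by the conjugated 6'-OBn), giving naphthalenone/isotoluene 17, whose keto–enol tautomerisation and proton-shuttled 1,3-hydrogen shift (exocyclic CH2 to CH3) restore both aromatic rings irreversibly and turn the ether oxygen into the 2-OH and the OCH2 carbon into the 2'-CH3; each naphthalene gives up far less resonance energy than a benzene ring would, the base and the non-polar dilute medium suppress the ionic 1,3-shift, and the axis forms racemic; the closest known reaction types are the aromatic Claisen rearrangement of allyl 2-naphthyl ethers and the benzyl-Claisen rearrangement of benzyl vinyl ethers, benzyl ketene acetals and benzyl alkynyl ethers, which has not been shown for arylmethyl aryl ethers.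

**Step 11**
Reactants: 18 1-[4,6-bis(benzyloxy)-5-methoxy-2-methylnaphthalen-1-yl]-4,5-dimethoxy-7-methylnaphthalen-2-ol
Product: 19 1-(4,6-dihydroxy-5-methoxy-2-methylnaphthalen-1-yl)-4,5-dimethoxy-7-methylnaphthalen-2-ol (CNP0288130.0)
Conditions: H2 (1 atm), Pd/C (10 wt% Pd), EtOAc–MeOH, rt; work-up under N2
Reagents that add atoms: none
Why: Hydrogenolysis of the two benzyl aryl ethers; methyl ethers, the naphthalene rings and the biaryl bond are untouched.

**Compound list**
1 | 3,5-dimethylanisole | COc1cc(C)cc(C)c1 | starting material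
2 | methyl chloroformate | COC(=O)Cl | starting material
3 | methyl 2-methoxy-4,6-dimethylbenzoate | COC(=O)c1c(C)cc(C)cc1OC | intermediate
4 | N-methoxy-N-methylacetamide | CC(=O)N(C)OC | starting material
5 | methyl 2-methoxy-4-methyl-6-(2-oxopropyl)benzoate | COC(=O)c1c(CC(C)=O)cc(C)cc1OC | intermediate (not isolated)
6 | 8-methoxy-6-methylnaphthalene-1,3-diol | COc1cc(C)cc2cc(O)cc(O)c12 | intermediate
7 | 6-bromovanillin (2-bromo-4-hydroxy-5-methoxybenzaldehyde) | O=Cc1cc(OC)c(O)cc1Br | starting material
8 | dimethyl succinate | COC(=O)CCC(=O)OC | starting material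
9 | (E)-4-(2-bromo-4-hydroxy-5-methoxyphenyl)-3-(methoxycarbonyl)but-3-enoic acid | COC(=O)/C(CC(=O)O)=C/c1cc(OC)c(O)cc1Br | intermediate
10 | methyl 4,6-diacetoxy-8-bromo-5-methoxy-2-naphthoate | COC(=O)c1cc(OC(C)=O)c2c(OC)c(OC(C)=O)cc(Br)c2c1 | intermediate
11 | methyl 4,6-diacetoxy-5-methoxy-2-naphthoate | COC(=O)c1cc(OC(C)=O)c2c(OC)c(OC(C)=O)ccc2c1 | intermediate
12 | methyl 4,6-dihydroxy-5-methoxy-2-naphthoate | COC(=O)c1cc(O)c2c(OC)c(O)ccc2c1 | intermediate (not isolated)
13 | methyl 4,6-bis(benzyloxy)-5-methoxy-2-naphthoate | COC(=O)c1cc(OCc3ccccc3)c2c(OC)c(OCc3ccccc3)ccc2c1 | intermediate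
14 | [4,6-bis(benzyloxy)-5-methoxynaphthalen-2-yl]methanol | OCc1cc(OCc3ccccc3)c2c(OC)c(OCc3ccccc3)ccc2c1 | intermediate
15 | 3-{[4,6-bis(benzyloxy)-5-methoxynaphthalen-2-yl]methoxy}-8-methoxy-6-methylnaphthalen-1-ol | COc1cc(C)cc2cc(OCc3cc(OCc5ccccc5)c4c(OC)c(OCc5ccccc5)ccc4c3)cc(O)c12 | intermediate
16 | 3-{[4,6-bis(benzyloxy)-5-methoxynaphthalen-2-yl]methoxy}-1,8-dimethoxy-6-methylnaphthalene | COc1cc(C)cc2cc(OCc3cc(OCc5ccccc5)c4c(OC)c(OCc5ccccc5)ccc4c3)cc(OC)c12 | intermediate
17 | 1-[4,6-bis(benzyloxy)-5-methoxy-2-methylidene-1,2-dihydronaphthalen-1-yl]-4,5-dimethoxy-7-methylnaphthalen-2(1H)-one (two transient sp3 centres, configuration not defined, lost on rearomatisation) | C=C1C=C(OCc2ccccc2)c3c(OC)c(OCc2ccccc2)ccc3C1C4C(=O)C=C(OC)c5c(OC)cc(C)cc54 | intermediate (not isolated)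
18 | 1-[4,6-bis(benzyloxy)-5-methoxy-2-methylnaphthalen-1-yl]-4,5-dimethoxy-7-methylnaphthalen-2-ol (racemic axis) | COc1cc(C)cc2c(-c3c(C)cc(OCc5ccccc5)c4c(OC)c(OCc5ccccc5)ccc34)c(O)cc(OC)c12 | intermediate
19 | 1-(4,6-dihydroxy-5-methoxy-2-methylnaphthalen-1-yl)-4,5-dimethoxy-7-methylnaphthalen-2-ol (racemic axis) | COc1cc(C)cc2c(-c3c(C)cc(O)c4c(OC)c(O)ccc34)c(O)cc(OC)c12 | target

**Totals**
Total step count: 11. Longest linear sequence: 9 steps (7 to 19, steps 3–11); the other branch (1 to 6) is 2 steps.

**Steps most likely to fail**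

Step 10 (the new rearrangement). The ether may instead ionise or homolyse, giving 1,3-shift (C-naphthylmethylated) products, or react too slowly. Fallback with known chemistry, from 16 to 19: NBS (1.0 equiv, DMF, −20 °C) brominates the most electron-rich position of 16, the one ortho to the ether oxygen and para to OMe, giving 4-bromo-3-{[4,6-bis(benzyloxy)-5-methoxynaphthalen-2-yl]methoxy}-1,8-dimethoxy-6-methylnaphthalene F1. Intramolecular Pd-catalysed direct C–H arylation (Pd(OAc)2, PCy3·HBF4, K2CO3, DMA, 130 °C) then closes a six-membered ring onto C1' of naphthalene B. This gives the bridged cyclic ether, the bis(benzyloxy)trimethoxymethyl-6H-dinaphtho[2,1-b:1',2'-d]pyran F2, in which C1 is bonded to C1' and the OCH2 bridge links C2 to C2'. Hydrogenolysis (H2, Pd(OH)2/C, EtOAc–AcOH) cleaves the ring benzylic C–O bond together with the two benzyl ethers and gives 19 directly.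

Step 8 (site-selective Mitsunobu). Bis-etherification, reaction at the peri OH or C-alkylation of the electron-rich diol could lower the yield. Fallback, from 6 to 16: TIPSCl and imidazole (CH2Cl2, 0 °C) silylate only the free 3-OH to give 8-methoxy-6-methyl-3-[(triisopropylsilyl)oxy]naphthalen-1-ol F3. MeI/K2CO3 in acetone methylates the peri OH to give [(4,5-dimethoxy-7-methylnaphthalen-2-yl)oxy]triisopropylsilane F4. Bu4NF in THF releases 4,5-dimethoxy-7-methylnaphthalen-2-ol F5, which has a single OH. Mitsunobu coupling of F5 with 14 (PPh3, DIAD) then gives 16 without passing through 15.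

Step 3 (Stobbe condensation on the free phenol). The phenoxide deactivates the aldehyde and the reaction may stall. Fallback, from 7 to 13: BnBr/K2CO3 in DMF gives 4-(benzyloxy)-2-bromo-5-methoxybenzaldehyde F6. Stobbe condensation with 8 (KOt-Bu, t-BuOH, reflux) gives (E)-4-[4-(benzyloxy)-2-bromo-5-methoxyphenyl]-3-(methoxycarbonyl)but-3-enoic acid F7. Ac2O/NaOAc at 140 °C closes the ring to methyl 4-acetoxy-6-(benzyloxy)-8-bromo-5-methoxy-2-naphthoate F8. H2 over Pd/C with NaOAc removes bromine and the benzyl group to give methyl 4-acetoxy-6-hydroxy-5-methoxy-2-naphthoate F9. The conditions of step 6 (K2CO3/MeOH, then BnBr/DMF) convert F9 through 12 into 13.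

**Further compounds**
F1 | step 10 | 4-bromo-3-{[4,6-bis(benzyloxy)-5-methoxynaphthalen-2-yl]methoxy}-1,8-dimethoxy-6-methylnaphthalene | COc1cc(C)cc2c(Br)c(OCc3cc(OCc5ccccc5)c4c(OC)c(OCc5ccccc5)ccc4c3)cc(OC)c12
F2 | step 10 | bis(benzyloxy)trimethoxymethyl-6H-dinaphtho[2,1-b:1',2'-d]pyran (cyclic ether, C1–C1' bonded, OCH2 bridge from C2 to C2') | COc1cc(C)cc2c3c(OCc4cc(OCc7ccccc7)c5c(OC)c(OCc7ccccc7)ccc5c43)cc(OC)c12
F3 | step 8 | 8-methoxy-6-methyl-3-[(triisopropylsilyl)oxy]naphthalen-1-ol | COc1cc(C)cc2cc(O[Si](C(C)C)(C(C)C)C(C)C)cc(O)c12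
F4 | step 8 | [(4,5-dimethoxy-7-methylnaphthalen-2-yl)oxy]triisopropylsilane | COc1cc(C)cc2cc(O[Si](C(C)C)(C(C)C)C(C)C)cc(OC)c12
F5 | step 8 | 4,5-dimethoxy-7-methylnaphthalen-2-ol | COc1cc(C)cc2cc(O)cc(OC)c12
F6 | step 3 | 4-(benzyloxy)-2-bromo-5-methoxybenzaldehyde | O=Cc1cc(OC)c(OCc2ccccc2)cc1Br
F7 | step 3 | (E)-4-[4-(benzyloxy)-2-bromo-5-methoxyphenyl]-3-(methoxycarbonyl)but-3-enoic acid | COC(=O)/C(CC(=O)O)=C/c1cc(OC)c(OCc2ccccc2)cc1Br
F8 | step 3 | methyl 4-acetoxy-6-(benzyloxy)-8-bromo-5-methoxy-2-naphthoate | COC(=O)c1cc(OC(C)=O)c2c(OC)c(OCc3ccccc3)cc(Br)c2c1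
F9 | step 3 | methyl 4-acetoxy-6-hydroxy-5-methoxy-2-naphthoate | COC(=O)c1cc(OC(C)=O)c2c(OC)c(O)ccc2c1
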